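At reading time t, a flask that consumes G and D one for one at rate kGD shows a climbing log-ratio L = ln[(D/G)(g/d)]. Here g and d are the charges of G and D, and k is the second-order rate constant. Then L rises at k(d − g), from a start-up lag τ onward. With y the fraction of G read as Q, D = d − yg and G = g − yg.

| setting | Monday's | Wednesday's | Friday's | flask |
|---|---|---|---|---|
| G | 14 mM | 21 mM | 28 mM | 28 mM |
| D | 33.6 mM | 33.6 mM | 67 mM | 33.6 mM |
| X | 28 mM | 28 mM | 28 mM | 28.0 mM |
| remark | run made earlier | run made earlier | run made earlier |  |
| time |  |  |  | 25 min |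

| run | time / min | Q / % |
|---|---|---|
| Monday's | 2.00 | 7.2 |
| Monday's | 5.00 | 18.4 |
| Monday's | 10.0 | 33.7 |
| Monday's | 15.0 | 45.1 |
| Wednesday's | 1.33 | 3.1 |
| Wednesday's | 3.00 | 10.8 |
| Wednesday's | 6.00 | 22.0 |
| Wednesday's | 15.0 | 43.6 |
| Friday's | 2.00 | 13.4 |
| Friday's | 5.00 | 31.4 |
| Friday's | 10.0 | 54.4 |
| Friday's | 15.0 | 67.8 |

(each reading ± 0.5 percentage points)

- amount of Q in percent of the G charged, at 80 s, 6.0 min and 25 min

I take Wednesday's readings at 3.00 min and 15.0 min, which give L = 0.0444 and 0.255. Over Wednesday's excess of 12.6 mM, these read as 0.00139 mM⁻¹ min⁻¹, the second-order rate constant k, and a lag τ = 0.465 min, both carrying the scatter.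

The flask has Wednesday's D and more G, so both start with the same fractional loss of G, kd = 0.0467 min⁻¹. But the flask's excess of D is 5.60 mM, and G is the limiting reagent. I reckon the flask at 41.8% at 15.0 min, less than Wednesday's reading of 43.6%, because I reckon the flask's D by then at 21.9 mM, against 24.4 mM from Wednesday's reading. The same line gives me 3.91%, 20.9% and 55.8% at the asked times.

The forecast says 4.1%, 21.2% and 55.9%, on the same form with a lag of about 0.35 min: “This suggests a brief intermediate or start-up step.”

The flask gives 3.94%, 21.0% and 55.8%.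

    Z → Q (k = 0.0294 s⁻¹)
    G + D ⇌ Z (K = 8.42 L mol⁻¹, k = 0.0266 L mol⁻¹ s⁻¹)
    X + Z → J (k = 0.0160 L mol⁻¹ s⁻¹)

At 25.0 min, Z in the flask has a half-life of 0.39 min by its making of Q, far shorter than the 25 min of G by the forward step to Z alone; G + D to Z is the rate-limiting step, and Z stands at 0.618% of the G charged. With 52% of the flask's D charge left, k puts G's half-life at that moment at 28.4 min. On Friday's charge, k and τ give 67.3% at 15.0 min, where the reading is 67.8%.

The runs come from a simulation for an exercise; noise was put on by code.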